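**Plan**
1. Retrosynthetic cuts, in order: the four O–benzyl bonds (hydrogenolysis); the C3–OH and CH2–OH bonds (osmylation of a C3 exocyclic methylene); the C8a–C1 bond of ring B (Friedel–Crafts opening of a C1–C2 oxirane); the two oxirane C–O bonds (asymmetric epoxidation of an (E)-allylic alcohol); the C2–C3 bond (Negishi coupling).
2. Forward: the pendant-ring aldehyde becomes an α-bromocinnamate and the ring A bromide a 2-bromoallyl arene; the two are joined at C2–C3 to a cross-conjugated diene ester; reduction, epoxidation and oxidation give a benzyl glycidate; ring B is closed; the C3 glycol is added; all benzyl groups are removed.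
3. Enabling feature: C1 is benzylic to the 3,4,5-trioxygenated pendant ring and vicinal to the carbinol carbon C2 that carries the carboxyl group, and C8a of ring A lies para to the C6 methoxy group. A strained C1–C2 oxirane bearing the C2 ester is therefore opened only at C1 by C8a, which closes ring B and unveils the C2 hydroxyl in one event.
4. Stereochemistry: C1 and C2 come from a Sharpless epoxidation (L-(+)-tartrate) of a geometrically defined alkene, C1 being relayed with inversion in the ring closure; C3 comes from substrate-controlled osmylation of the tetralin, anti to the C2 hydroxyl and to the C1 aryl group.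

Key step: step 8

Remark: the tetralin numbering of the target (C1–C4, C4a, C5–C8, C8a; pendant aryl on C1, carboxyl on C2) is used for every intermediate, and compounds 1, 3, 6 and 7 are assumed to be purchasable as such.

Step 1
Reactants: 1 3,4-dihydroxy-5-methoxybenzaldehyde
Product: 2 3,4-bis(benzyloxy)-5-methoxybenzaldehyde
Conditions: BnBr (2.2 equiv), K2CO3, DMF, 60 °C
Reagents that add atoms: benzyl bromide, BrCc1ccccc1
Why: Williamson ether synthesis; both phenols are alkylated as phenoxides, the aldehyde is untouched, and benzyl is chosen so that every protecting group leaves in the last step.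

Step 2
Reactants: 2 3,4-bis(benzyloxy)-5-methoxybenzaldehyde; 3 ethyl (triphenylphosphoranylidene)acetate
Product: 5 ethyl (2Z)-3-[3,4-bis(benzyloxy)-5-methoxyphenyl]-2-bromoprop-2-enoate, via bromo ylide 4 (not isolated)
Conditions: 3, NBS, CH2Cl2, −20 °C; then 2, rt
Reagents that add atoms: N-bromosuccinimide, O=C1CCC(=O)N1Br
Why: Wittig reaction of a stabilised α-bromo ylide made in the flask (bromination at the ylide carbon, the succinimide anion removing the remaining proton); such ylides should place the aryl group trans to the ester, that is the (Z)-bromoalkene, and any minor (E)-isomer is removed by crystallisation.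

Step 3
Reactants: 6 1-(benzyloxy)-4-bromo-2-methoxybenzene; 7 2,3-dibromoprop-1-ene
Product: 9 1-(benzyloxy)-4-(2-bromoprop-2-en-1-yl)-2-methoxybenzene, via aryl Grignard reagent 8 (not isolated)
Conditions: 6, Mg, THF, 40 °C; then 7, CuI (5 mol %), −20 °C to rt
Reagents that add atoms: none
Why: copper-catalysed allylation of a Grignard reagent; only the allylic C–Br bond of 7 reacts and the vinylic bromide is kept for the next coupling.

Step 4
Reactants: 9 1-(benzyloxy)-4-(2-bromoprop-2-en-1-yl)-2-methoxybenzene; 5 ethyl (2Z)-3-[3,4-bis(benzyloxy)-5-methoxyphenyl]-2-bromoprop-2-enoate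
Product: 12 ethyl (2E)-2-{3-[4-(benzyloxy)-3-methoxyphenyl]prop-1-en-2-yl}-3-[3,4-bis(benzyloxy)-5-methoxyphenyl]prop-2-enoate, via alkenylmagnesium bromide 10 (not isolated), via alkenylzinc chloride 11 (not isolated)
Conditions: 9, Mg, LiCl, THF, rt; ZnCl2, 0 °C; then 5, Pd(PPh3)4 (5 mol %), THF, 45 °C
Reagents that add atoms: none
Why: Negishi coupling; oxidative addition of the zerovalent palladium catalyst into the C–Br bond of 5 and reductive elimination proceed with retention, so the alkenyl group takes the place of bromine cis to the aryl group, and the organozinc leaves the ester alone.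

Step 5
Reactants: 12 ethyl (2E)-2-{3-[4-(benzyloxy)-3-methoxyphenyl]prop-1-en-2-yl}-3-[3,4-bis(benzyloxy)-5-methoxyphenyl]prop-2-enoate
Product: 13 (2E)-2-{3-[4-(benzyloxy)-3-methoxyphenyl]prop-1-en-2-yl}-3-[3,4-bis(benzyloxy)-5-methoxyphenyl]prop-2-en-1-ol
Conditions: i-Bu2AlH (2.5 equiv), CH2Cl2, −78 °C; aq. KNaC4H4O6 work-up
Reagents that add atoms: none
Why: hydride reduction of the conjugated ester to the primary allylic alcohol by 1,2-addition only; the alkene geometry is untouched.

Step 6
Reactants: 13 (2E)-2-{3-[4-(benzyloxy)-3-methoxyphenyl]prop-1-en-2-yl}-3-[3,4-bis(benzyloxy)-5-methoxyphenyl]prop-2-en-1-ol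
Product: 14 [(2S,3S)-2-{3-[4-(benzyloxy)-3-methoxyphenyl]prop-1-en-2-yl}-3-[3,4-bis(benzyloxy)-5-methoxyphenyl]oxiran-2-yl]methanol
Conditions: Ti(OiPr)4 (10 mol %), L-(+)-diisopropyl tartrate (12 mol %), t-BuOOH (2 equiv, in isooctane), 4 Å molecular sieves, CH2Cl2, −25 °C
Reagents that add atoms: tert-butyl hydroperoxide, CC(C)(C)OO
Why: Sharpless asymmetric epoxidation; the Ti(OiPr)4/tartrate catalyst delivers oxygen only to the alkene of the allylic alcohol (the 1,1-disubstituted alkene is homoallylic), syn addition keeps the aryl group cis to the alkenyl arm, and L-(+)-tartrate should give the (2S,3S)-epoxy alcohol as it does for other (E)-2,3-disubstituted allylic alcohols, so both oxirane stereocentres are set by reagent control.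

Step 7
Reactants: 14 [(2S,3S)-2-{3-[4-(benzyloxy)-3-methoxyphenyl]prop-1-en-2-yl}-3-[3,4-bis(benzyloxy)-5-methoxyphenyl]oxiran-2-yl]methanol
Product: 16 benzyl (2R,3S)-2-{3-[4-(benzyloxy)-3-methoxyphenyl]prop-1-en-2-yl}-3-[3,4-bis(benzyloxy)-5-methoxyphenyl]oxirane-2-carboxylate, via sodium glycidate 15 (not isolated)
Conditions: TEMPO (20 mol %), PhI(OAc)2 (2.2 equiv), NaHCO3, MeCN/H2O, 0 °C to rt; aq. Na2S2O3; then BnBr, Bu4NBr (10 mol %), CH2Cl2/H2O, rt
Reagents that add atoms: water, O; benzyl bromide, BrCc1ccccc1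
Why: oxoammonium (TEMPO) oxidation of the primary alcohol through the aldehyde hydrate to the carboxylate, which the bicarbonate keeps as its sodium salt so that the acid-labile 3-aryl glycidic acid never forms, followed by phase-transfer O-alkylation of the carboxylate; neither oxirane stereocentre is touched (the descriptor at C2 changes only because the substituent priorities change).

Step 8
Reactants: 16 benzyl (2R,3S)-2-{3-[4-(benzyloxy)-3-methoxyphenyl]prop-1-en-2-yl}-3-[3,4-bis(benzyloxy)-5-methoxyphenyl]oxirane-2-carboxylate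
Product: 17 benzyl (1S,2S)-7-(benzyloxy)-1-[3,4-bis(benzyloxy)-5-methoxyphenyl]-2-hydroxy-6-methoxy-3-methylidene-1,2,3,4-tetrahydronaphthalene-2-carboxylate
Conditions: Sc(OTf)3 (10 mol %), 2,6-di-tert-butylpyridine (20 mol %), CH2Cl2 (0.01 M), −40 °C to 0 °C
Reagents that add atoms: none
Why: Sc(OTf)3 binds the oxirane oxygen and the ester carbonyl of 16 as a five-membered chelate, C8a of ring A (para to the C6 methoxy group) attacks the benzylic oxirane carbon C1 from the side opposite to the breaking C1–O bond, and loss of the proton from the arenium ion gives the tetralin with the former oxirane oxygen as the C2 hydroxyl. The closest known reaction type is the Lewis-acid-promoted intramolecular Friedel–Crafts epoxy-arene cyclisation, together with the opening of 3-aryl glycidic esters at the benzylic carbon by electron-rich arenes. Ring B is closed in the 6-endo-tet mode with respect to the oxirane (both oxirane carbons end up in the new ring), whereas 5-exo attack at C2 would need cleavage of the C2–O bond next to the ester. C1 is set by inversion at the (3S)-oxirane carbon, so that with the aryl group cis to the alkenyl arm in 16 the pendant aryl ends trans to the ester and cis to the C2 hydroxyl, while C2 keeps its C–O bond and its configuration from step 6. The step needs C1–O rather than C2–O cleavage, secured by the electron-withdrawing ester on C2 and the alkoxy-substituted aryl on C1; attack through the ring A position para to the methoxy group, which is the unhindered and most nucleophilic one; and survival of the exocyclic alkene, for which a catalytic Lewis acid, low temperature, high dilution and a hindered base that removes adventitious triflic acid are used. Should ionisation run ahead of C–C bond formation, the chelated half-chair with the pendant aryl pseudoaxial and anti to the pseudoaxial ester should still lead to the same diastereomer.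

Step 9
Reactants: 17 benzyl (1S,2S)-7-(benzyloxy)-1-[3,4-bis(benzyloxy)-5-methoxyphenyl]-2-hydroxy-6-methoxy-3-methylidene-1,2,3,4-tetrahydronaphthalene-2-carboxylate
Product: 18 benzyl (1S,2S,3R)-7-(benzyloxy)-1-[3,4-bis(benzyloxy)-5-methoxyphenyl]-2,3-dihydroxy-3-(hydroxymethyl)-6-methoxy-1,2,3,4-tetrahydronaphthalene-2-carboxylate
Conditions: OsO4 (5 mol %), NMO (2 equiv), acetone/H2O (5:1), rt
Reagents that add atoms: N-methylmorpholine N-oxide, C[N+]1([O-])CCOCC1; water, O
Why: catalytic osmylation (syn dihydroxylation) of the exocyclic 1,1-disubstituted alkene; OsO4 should add to the face anti to the allylic C2 hydroxyl and away from the pseudoaxial C1 aryl group that stands 1,3 to C3, which places the new C3 hydroxyl trans to the C2 hydroxyl and cis to the ester and sets C3 as (R).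

Step 10
Reactants: 18 benzyl (1S,2S,3R)-7-(benzyloxy)-1-[3,4-bis(benzyloxy)-5-methoxyphenyl]-2,3-dihydroxy-3-(hydroxymethyl)-6-methoxy-1,2,3,4-tetrahydronaphthalene-2-carboxylate
Product: 19 plicatic acid, (1S,2S,3R)-1-(3,4-dihydroxy-5-methoxyphenyl)-2,3,7-trihydroxy-3-(hydroxymethyl)-6-methoxy-1,2,3,4-tetrahydronaphthalene-2-carboxylic acid
Conditions: H2 (1 atm), Pd on carbon (10 wt % Pd), EtOAc/MeOH, rt, degassed work-up
Reagents that add atoms: none
Why: hydrogenolysis cleaves the three aryl benzyl ethers and the benzyl ester in one operation; the molecule holds no alkene and no other benzylic C–O bond, so no stereocentre is affected.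

**Compound list**
1 | 3,4-dihydroxy-5-methoxybenzaldehyde | O=Cc1cc(O)c(O)c(OC)c1 | starting material
2 | 3,4-bis(benzyloxy)-5-methoxybenzaldehyde | O=Cc1cc(OCc2ccccc2)c(OCc2ccccc2)c(OC)c1 | intermediate
3 | ethyl (triphenylphosphoranylidene)acetate | CCOC(=O)C=P(c1ccccc1)(c1ccccc1)c1ccccc1 | starting material
4 | ethyl bromo(triphenylphosphoranylidene)acetate (bromo ylide) | CCOC(=O)C(Br)=P(c1ccccc1)(c1ccccc1)c1ccccc1 | intermediate
5 | ethyl (2Z)-3-[3,4-bis(benzyloxy)-5-methoxyphenyl]-2-bromoprop-2-enoate (aryl cis to Br, trans to the ester) | CCOC(=O)/C(Br)=C/c1cc(OCc2ccccc2)c(OCc2ccccc2)c(OC)c1 | intermediate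
6 | 1-(benzyloxy)-4-bromo-2-methoxybenzene | COc1cc(Br)ccc1OCc1ccccc1 | starting material
7 | 2,3-dibromoprop-1-ene | C=C(Br)CBr | starting material
8 | [4-(benzyloxy)-3-methoxyphenyl]magnesium bromide | COc1cc([Mg]Br)ccc1OCc1ccccc1 | intermediate
9 | 1-(benzyloxy)-4-(2-bromoprop-2-en-1-yl)-2-methoxybenzene | COc1cc(CC(Br)=C)ccc1OCc1ccccc1 | intermediate
10 | {3-[4-(benzyloxy)-3-methoxyphenyl]prop-1-en-2-yl}magnesium bromide | COc1cc(CC(=C)[Mg]Br)ccc1OCc1ccccc1 | intermediate
11 | {3-[4-(benzyloxy)-3-methoxyphenyl]prop-1-en-2-yl}zinc chloride | COc1cc(CC(=C)[Zn]Cl)ccc1OCc1ccccc1 | intermediate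
12 | ethyl (2E)-2-{3-[4-(benzyloxy)-3-methoxyphenyl]prop-1-en-2-yl}-3-[3,4-bis(benzyloxy)-5-methoxyphenyl]prop-2-enoate (aryl cis to the alkenyl arm) | CCOC(=O)/C(=C/c1cc(OCc2ccccc2)c(OCc2ccccc2)c(OC)c1)C(=C)Cc1ccc(OCc2ccccc2)c(OC)c1 | intermediate
13 | (2E)-2-{3-[4-(benzyloxy)-3-methoxyphenyl]prop-1-en-2-yl}-3-[3,4-bis(benzyloxy)-5-methoxyphenyl]prop-2-en-1-ol | OC/C(=C/c1cc(OCc2ccccc2)c(OCc2ccccc2)c(OC)c1)C(=C)Cc1ccc(OCc2ccccc2)c(OC)c1 | intermediate
14 | [(2S,3S)-2-{3-[4-(benzyloxy)-3-methoxyphenyl]prop-1-en-2-yl}-3-[3,4-bis(benzyloxy)-5-methoxyphenyl]oxiran-2-yl]methanol | COc1cc(cc(OCc2ccccc2)c1OCc1ccccc1)[C@@H]1O[C@]1(CO)C(=C)Cc1ccc(OCc2ccccc2)c(OC)c1 | intermediate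
15 | sodium (2R,3S)-2-{3-[4-(benzyloxy)-3-methoxyphenyl]prop-1-en-2-yl}-3-[3,4-bis(benzyloxy)-5-methoxyphenyl]oxirane-2-carboxylate | COc1cc(cc(OCc2ccccc2)c1OCc1ccccc1)[C@@H]1O[C@]1(C(=O)[O-])C(=C)Cc1ccc(OCc2ccccc2)c(OC)c1.[Na+] | intermediate
16 | benzyl (2R,3S)-2-{3-[4-(benzyloxy)-3-methoxyphenyl]prop-1-en-2-yl}-3-[3,4-bis(benzyloxy)-5-methoxyphenyl]oxirane-2-carboxylate | COc1cc(cc(OCc2ccccc2)c1OCc1ccccc1)[C@@H]1O[C@]1(C(=O)OCc1ccccc1)C(=C)Cc1ccc(OCc2ccccc2)c(OC)c1 | intermediate
17 | benzyl (1S,2S)-7-(benzyloxy)-1-[3,4-bis(benzyloxy)-5-methoxyphenyl]-2-hydroxy-6-methoxy-3-methylidene-1,2,3,4-tetrahydronaphthalene-2-carboxylate | COc1cc2c(cc1OCc1ccccc1)[C@H](c1cc(OCc3ccccc3)c(OCc3ccccc3)c(OC)c1)[C@@](O)(C(=O)OCc1ccccc1)C(=C)C2 | intermediate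
18 | benzyl (1S,2S,3R)-7-(benzyloxy)-1-[3,4-bis(benzyloxy)-5-methoxyphenyl]-2,3-dihydroxy-3-(hydroxymethyl)-6-methoxy-1,2,3,4-tetrahydronaphthalene-2-carboxylate | COc1cc2c(cc1OCc1ccccc1)[C@H](c1cc(OCc3ccccc3)c(OCc3ccccc3)c(OC)c1)[C@@](O)(C(=O)OCc1ccccc1)[C@](O)(CO)C2 | intermediate
19 | plicatic acid, (1S,2S,3R)-1-(3,4-dihydroxy-5-methoxyphenyl)-2,3,7-trihydroxy-3-(hydroxymethyl)-6-methoxy-1,2,3,4-tetrahydronaphthalene-2-carboxylic acid | COc1cc2c(cc1O)[C@H](c1cc(O)c(O)c(OC)c1)[C@@](O)(C(=O)O)[C@](O)(CO)C2 | target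

**Count**
Total steps: 10. Longest linear sequence: 9 steps (1 → 2 → 5 → 12 → 13 → 14 → 16 → 17 → 18 → 19); step 3 is the side branch to 9.

**The three steps most likely to fail**

Step 8. During or after C1–O cleavage, a 1,2-shift of the ester or of the alkenyl group from C2 to C1 (semipinacol-type rearrangement of the glycidic ester) may outrun arene attack. The exocyclic double bond may also migrate into conjugation with ring A, or ionisation to a free benzylic cation may erode the inversion. The fallback closes the ring at the alcohol oxidation level, where the hydroxymethyl and oxirane oxygens chelate the Lewis acid and activate C3 of the 2,3-epoxy alcohol under milder conditions, and where no ester is present to migrate. It sets out from 14: Ti(OiPr)4 (1.5 equiv) in CH2Cl2 at 0 °C to rt (BF3·OEt2 at −78 °C if more activation is needed) should give the tetralin diol F1 by the same invertive attack of C8a on C1. Parikh–Doering oxidation (SO3·pyridine, DMSO, i-Pr2NEt) of the primary alcohol should then give the hydroxy aldehyde F2, and Pinnick oxidation (NaClO2, NaH2PO4, 2-methylbut-2-ene, t-BuOH/H2O) the hydroxy acid F3, which is no longer a glycidic acid. Benzylation (BnBr, KHCO3, DMF) brings the route back at 17.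

Step 9. Poor facial selectivity: if the half-chair with the ester pseudoaxial dominates, the osmium reagent may be pushed to the face of the C2 hydroxyl and give the C3 epimer. The fallback delivers carbon instead of oxygen to C3, so that the same facial bias works in the right sense. It sets out from 17 (an epimeric diol is cut by periodate to the same ketone): OsO4 (cat.)/NaIO4/2,6-lutidine in dioxane/H2O (Lemieux–Johnson cleavage) should give the 3-oxotetralin F4. Addition of [dimethyl(propan-2-yloxy)silyl]methylmagnesium chloride (CeCl3, THF, −78 °C) should then give the silylmethyl carbinol F5; here the C2 alkoxide chelates the C3 carbonyl and the nucleophile enters anti to the ester, from the face of the C2 hydroxyl. Tamao–Fleming oxidation (H2O2, KF, KHCO3, THF/MeOH) turns C–Si into C–OH and brings the route back at 18.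

Step 4. Slow transmetalation or reductive elimination at the hindered α-carbon of the enoate, or E/Z scrambling of the α-palladated enoate, would cost yield or the geometric purity on which steps 6 and 8 depend. The fallback builds the same trisubstituted alkene by carbometalation of an alkyne instead of cross-coupling. It sets out from 2: Corey–Fuchs olefination (CBr4, PPh3, CH2Cl2, 0 °C) should give the dibromoalkene F6, and n-BuLi (2.1 equiv, THF, −78 °C) followed by paraformaldehyde the propargylic alcohol F7. Copper-catalysed anti-carbomagnesiation of F7 with the alkenyl Grignard reagent 10 (3 equiv, CuI 10 mol %, THF/toluene, rt to 50 °C) adds the alkenyl group to the alkyne carbon next to CH2OH. Protonation of the chelated five-membered alkenylmagnesium alkoxide then leaves the aryl group cis to the alkenyl arm. The route comes back at 13; steps 2, 4 and 5 are bypassed.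

Further compounds
F1 | step 8 | (1S,2S)-7-(benzyloxy)-1-[3,4-bis(benzyloxy)-5-methoxyphenyl]-2-(hydroxymethyl)-6-methoxy-3-methylidene-1,2,3,4-tetrahydronaphthalen-2-ol | COc1cc2c(cc1OCc1ccccc1)[C@H](c1cc(OCc3ccccc3)c(OCc3ccccc3)c(OC)c1)[C@@](O)(CO)C(=C)C2
F2 | step 8 | (1S,2S)-7-(benzyloxy)-1-[3,4-bis(benzyloxy)-5-methoxyphenyl]-2-hydroxy-6-methoxy-3-methylidene-1,2,3,4-tetrahydronaphthalene-2-carbaldehyde | COc1cc2c(cc1OCc1ccccc1)[C@H](c1cc(OCc3ccccc3)c(OCc3ccccc3)c(OC)c1)[C@@](O)(C=O)C(=C)C2
F3 | step 8 | (1S,2S)-7-(benzyloxy)-1-[3,4-bis(benzyloxy)-5-methoxyphenyl]-2-hydroxy-6-methoxy-3-methylidene-1,2,3,4-tetrahydronaphthalene-2-carboxylic acid | COc1cc2c(cc1OCc1ccccc1)[C@H](c1cc(OCc3ccccc3)c(OCc3ccccc3)c(OC)c1)[C@@](O)(C(=O)O)C(=C)C2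
F4 | step 9 | benzyl (1S,2S)-7-(benzyloxy)-1-[3,4-bis(benzyloxy)-5-methoxyphenyl]-2-hydroxy-6-methoxy-3-oxo-1,2,3,4-tetrahydronaphthalene-2-carboxylate | COc1cc2c(cc1OCc1ccccc1)[C@H](c1cc(OCc3ccccc3)c(OCc3ccccc3)c(OC)c1)[C@@](O)(C(=O)OCc1ccccc1)C(=O)C2
F5 | step 9 | benzyl (1S,2S,3S)-7-(benzyloxy)-1-[3,4-bis(benzyloxy)-5-methoxyphenyl]-3-{[dimethyl(propan-2-yloxy)silyl]methyl}-2,3-dihydroxy-6-methoxy-1,2,3,4-tetrahydronaphthalene-2-carboxylate | COc1cc2c(cc1OCc1ccccc1)[C@H](c1cc(OCc3ccccc3)c(OCc3ccccc3)c(OC)c1)[C@@](O)(C(=O)OCc1ccccc1)[C@](O)(C[Si](C)(C)OC(C)C)C2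
F6 | step 4 | 1,2-bis(benzyloxy)-5-(2,2-dibromoethenyl)-3-methoxybenzene | BrC(Br)=Cc1cc(OCc2ccccc2)c(OCc2ccccc2)c(OC)c1
F7 | step 4 | 3-[3,4-bis(benzyloxy)-5-methoxyphenyl]prop-2-yn-1-ol | OCC#Cc1cc(OCc2ccccc2)c(OCc2ccccc2)c(OC)c1
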